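**Retrosynthetic overview**
- The C3' prenyl group comes from a C3' allyl group by olefin cross-metathesis, and the allyl group from a 2'-O-allyl ether by aromatic Claisen rearrangement (C3' is the only open ortho position).
- The isoflavone core comes from a 2'-hydroxychalcone by oxidative 1,2-aryl shift with trivalent thallium nitrate, then acid ring closure. Ring C (the pyranone) is the only ring built; rings A and B are bought as benzene rings.
- The chalcone comes from a Claisen–Schmidt aldol condensation of a ring A acetophenone with a ring B benzaldehyde; this C–C bond joins the two halves.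
- The ring B aldehyde comes from isovanillin (MOM protection, Baeyer–Villiger oxidation, ortho-formylation, O-benzylation); ring A comes from 2,4-dihydroxyacetophenone.
- Protecting groups: benzyl on the 2'-oxygen (survives acid, removed by hydrogenolysis to place the allyl ether); MOM on the 7- and 4'-oxygens (removed last).

Assumption: the target has no stereocentre and no stereogenic double bond, so "single enantiomer" is taken to mean the achiral compound exactly as drawn.

**Route**

Step 1
Reactants: 1 isovanillin (3-hydroxy-4-methoxybenzaldehyde)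
Product: 2 4-methoxy-3-(methoxymethoxy)benzaldehyde
Conditions: MOMCl (1.3 equiv), K2CO3, acetone, 0 °C to rt
Reagents that add atoms: chloromethyl methyl ether (MOMCl), COCCl
Why: Williamson-type O-alkylation of the only phenol gives an acetal ether that withstands the peracid, base and aldol steps ahead.

Step 2
Reactants: 2 4-methoxy-3-(methoxymethoxy)benzaldehyde
Product: 4 4-methoxy-3-(methoxymethoxy)phenol, via aryl formate 3 (not isolated)
Conditions: mCPBA (1.3 equiv), DCM, rt; then K2CO3, MeOH, rt
Reagents that add atoms: meta-chloroperoxybenzoic acid (mCPBA), OOC(=O)c1cccc(Cl)c1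
Why: Baeyer–Villiger oxidation of an electron-rich benzaldehyde proceeds by aryl migration (assisted by the para-methoxy group) to the aryl formate, which mild methanolysis cleaves to the phenol.

Step 3
Reactants: 4 4-methoxy-3-(methoxymethoxy)phenol
Product: 6 2-hydroxy-5-methoxy-4-(methoxymethoxy)benzaldehyde, via benzylic alcohol 5 (not isolated)
Conditions: MgCl2 (2 equiv), Et3N (4 equiv), paraformaldehyde (6 equiv), MeCN, reflux
Reagents that add atoms: paraformaldehyde (as formaldehyde), C=O
Why: Magnesium-phenoxide-directed ortho-formylation (Casnati–Skattebøl) delivers formaldehyde only ortho to the free OH and prefers the unhindered C6 over the position flanked by the OMOM group, the hydroxymethyl intermediate being oxidised in the flask by a second formaldehyde through Oppenauer-type hydride transfer.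

Step 4
Reactants: 6 2-hydroxy-5-methoxy-4-(methoxymethoxy)benzaldehyde
Product: 7 2-(benzyloxy)-5-methoxy-4-(methoxymethoxy)benzaldehyde
Conditions: BnBr, K2CO3, DMF, 60 °C
Reagents that add atoms: benzyl bromide, BrCc1ccccc1
Why: Williamson etherification of the salicylaldehyde OH installs a benzyl ether that survives base, trivalent thallium and hot methanolic HCl yet is removable later by hydrogenolysis.

Step 5
Reactants: 8 2,4-dihydroxyacetophenone
Product: 9 1-[2-hydroxy-4-(methoxymethoxy)phenyl]ethan-1-one
Conditions: MOMCl (1.1 equiv), K2CO3, acetone, rt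
Reagents that add atoms: chloromethyl methyl ether (MOMCl), COCCl
Why: Selective Williamson MOM etherification occurs at the 4-OH because the 2-OH is hydrogen-bonded to the ketone and far less nucleophilic.

Step 6
Reactants: 7 2-(benzyloxy)-5-methoxy-4-(methoxymethoxy)benzaldehyde; 9 1-[2-hydroxy-4-(methoxymethoxy)phenyl]ethan-1-one
Product: 11 (E)-3-[2-(benzyloxy)-5-methoxy-4-(methoxymethoxy)phenyl]-1-[2-hydroxy-4-(methoxymethoxy)phenyl]prop-2-en-1-one, via aldol adduct 10 (not isolated)
Conditions: KOH (50% aq.), EtOH, rt, 48 h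
Reagents that add atoms: none
Why: Claisen–Schmidt crossed aldol condensation works because the aldehyde cannot enolise and the methyl ketone is the only enolisable partner; the racemic aldol adduct dehydrates by E1cB to the thermodynamically favoured E-enone, so no stereocentre persists.

Step 7
Reactants: 11 (E)-3-[2-(benzyloxy)-5-methoxy-4-(methoxymethoxy)phenyl]-1-[2-hydroxy-4-(methoxymethoxy)phenyl]prop-2-en-1-one
Product: 12 2-[2-(benzyloxy)-5-methoxy-4-(methoxymethoxy)phenyl]-1-[2-hydroxy-4-(methoxymethoxy)phenyl]-3,3-dimethoxypropan-1-one (racemic, used crude)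
Conditions: Tl(NO3)3·3H2O (trivalent thallium nitrate, 1.1 equiv), MeOH/HC(OMe)3 1:1, rt, 2 h; NaHCO3 work-up
Reagents that add atoms: methanol, CO
Why: Oxythallation of the enone in methanol followed by 1,2-shift of the electron-rich aryl group (oxidative rearrangement of a 2'-hydroxychalcone) gives the 2-aryl-3,3-dimethoxypropanone skeleton of an isoflavone; the new C2 stereocentre is racemic and is destroyed in the next step.

Step 8
Reactants: 12 2-[2-(benzyloxy)-5-methoxy-4-(methoxymethoxy)phenyl]-1-[2-hydroxy-4-(methoxymethoxy)phenyl]-3,3-dimethoxypropan-1-one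
Product: 13 3-[2-(benzyloxy)-4-hydroxy-5-methoxyphenyl]-7-hydroxy-4H-chromen-4-one
Conditions: HCl (3 M in MeOH), reflux, 3 h
Reagents that add atoms: none
Why: Acid-catalysed acetal exchange lets the ortho phenol of ring A attack the acetal carbon and loss of methanol closes and aromatises the pyranone (ring C), while the same acid cleaves both MOM acetals and leaves the benzyl ether, which blocks the competing ring B cyclisation, untouched.

Step 9
Reactants: 13 3-[2-(benzyloxy)-4-hydroxy-5-methoxyphenyl]-7-hydroxy-4H-chromen-4-one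
Product: 14 3-[2-(benzyloxy)-5-methoxy-4-(methoxymethoxy)phenyl]-7-(methoxymethoxy)-4H-chromen-4-one
Conditions: MOMCl (3 equiv), K2CO3, acetone, rt to 50 °C
Reagents that add atoms: chloromethyl methyl ether (MOMCl), COCCl
Why: Williamson MOM etherification of both free phenols, with the 2'-oxygen still benzylated, gives acetal ethers that tolerate hydrogenolysis, allylation, heat and metathesis.

Step 10
Reactants: 14 3-[2-(benzyloxy)-5-methoxy-4-(methoxymethoxy)phenyl]-7-(methoxymethoxy)-4H-chromen-4-one
Product: 15 3-[2-hydroxy-5-methoxy-4-(methoxymethoxy)phenyl]-7-(methoxymethoxy)-4H-chromen-4-one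
Conditions: H2 (1 atm), 10% Pd/C, EtOAc/THF, rt, monitored by TLC
Reagents that add atoms: none
Why: Catalytic hydrogenolysis cleaves the benzylic C–O bond selectively at room temperature and one atmosphere, unmasking only the 2'-OH while the MOM ethers and the chromone survive.

Step 11
Reactants: 15 3-[2-hydroxy-5-methoxy-4-(methoxymethoxy)phenyl]-7-(methoxymethoxy)-4H-chromen-4-one
Product: 16 3-[2-(allyloxy)-5-methoxy-4-(methoxymethoxy)phenyl]-7-(methoxymethoxy)-4H-chromen-4-one
Conditions: allyl bromide, K2CO3, acetone, reflux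
Reagents that add atoms: allyl bromide, C=CCBr
Why: Williamson O-allylation of the single free phenol sets up the aromatic Claisen rearrangement.

Step 12
Reactants: 16 3-[2-(allyloxy)-5-methoxy-4-(methoxymethoxy)phenyl]-7-(methoxymethoxy)-4H-chromen-4-one
Product: 18 3-[3-allyl-2-hydroxy-5-methoxy-4-(methoxymethoxy)phenyl]-7-(methoxymethoxy)-4H-chromen-4-one, via ortho-dienone 17 (not isolated)
Conditions: N,N-diethylaniline, 190 °C, sealed tube, argon
Reagents that add atoms: none
Why: The aromatic Claisen rearrangement ([3,3]-sigmatropic) can deliver the allyl group only to C3' because the other ortho position carries the chromone, and the racemic dienone intermediate re-aromatises by tautomerisation, so no stereocentre persists.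

Step 13
Reactants: 18 3-[3-allyl-2-hydroxy-5-methoxy-4-(methoxymethoxy)phenyl]-7-(methoxymethoxy)-4H-chromen-4-one
Product: 19 3-[2-hydroxy-5-methoxy-4-(methoxymethoxy)-3-(3-methylbut-2-en-1-yl)phenyl]-7-(methoxymethoxy)-4H-chromen-4-one
Conditions: second-generation Grubbs catalyst (H2IMes)(PCy3)Cl2Ru=CHPh (5 mol%), 2-methyl-2-butene/DCM, 40 °C, sealed
Reagents that add atoms: 2-methyl-2-butene, CC=C(C)C
Why: Olefin cross-metathesis of a terminal allyl group with excess 2-methyl-2-butene reliably gives the trisubstituted prenyl alkene, is driven by loss of volatile propene, and tolerates the free phenol.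

Step 14
Reactants: 19 3-[2-hydroxy-5-methoxy-4-(methoxymethoxy)-3-(3-methylbut-2-en-1-yl)phenyl]-7-(methoxymethoxy)-4H-chromen-4-one
Product: 20 piscisoflavone A, 3-[2,4-dihydroxy-5-methoxy-3-(3-methylbut-2-en-1-yl)phenyl]-7-hydroxy-4H-chromen-4-one
Conditions: HCl (3 M in MeOH), rt to 40 °C, monitored by TLC
Reagents that add atoms: none
Why: Acid-catalysed acetal exchange with methanol removes both MOM groups under conditions mild enough that the prenyl group is not cyclised onto the neighbouring phenols, giving the achiral target.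

**Compound list**
1 | isovanillin (3-hydroxy-4-methoxybenzaldehyde) | COc1ccc(C=O)cc1O | starting material
2 | 4-methoxy-3-(methoxymethoxy)benzaldehyde | COCOc1cc(C=O)ccc1OC | intermediate
3 | aryl formate, 4-methoxy-3-(methoxymethoxy)phenyl formate (not isolated) | COCOc1cc(OC=O)ccc1OC | intermediate
4 | 4-methoxy-3-(methoxymethoxy)phenol | COCOc1cc(O)ccc1OC | intermediate
5 | benzylic alcohol, 2-(hydroxymethyl)-4-methoxy-5-(methoxymethoxy)phenol (not isolated) | COCOc1cc(O)c(CO)cc1OC | intermediate
6 | 2-hydroxy-5-methoxy-4-(methoxymethoxy)benzaldehyde | COCOc1cc(O)c(C=O)cc1OC | intermediate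
7 | 2-(benzyloxy)-5-methoxy-4-(methoxymethoxy)benzaldehyde | COCOc1cc(OCc2ccccc2)c(C=O)cc1OC | intermediate
8 | 2,4-dihydroxyacetophenone | CC(=O)c1ccc(O)cc1O | starting material
9 | 1-[2-hydroxy-4-(methoxymethoxy)phenyl]ethan-1-one | CC(=O)c1ccc(OCOC)cc1O | intermediate
10 | aldol adduct, 3-[2-(benzyloxy)-5-methoxy-4-(methoxymethoxy)phenyl]-3-hydroxy-1-[2-hydroxy-4-(methoxymethoxy)phenyl]propan-1-one (racemic, not isolated) | COCOc1ccc(C(=O)CC(O)c2cc(OC)c(OCOC)cc2OCc3ccccc3)c(O)c1 | intermediate
11 | (E)-3-[2-(benzyloxy)-5-methoxy-4-(methoxymethoxy)phenyl]-1-[2-hydroxy-4-(methoxymethoxy)phenyl]prop-2-en-1-one | COCOc1ccc(C(=O)/C=C/c2cc(OC)c(OCOC)cc2OCc3ccccc3)c(O)c1 | intermediate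
12 | 2-[2-(benzyloxy)-5-methoxy-4-(methoxymethoxy)phenyl]-1-[2-hydroxy-4-(methoxymethoxy)phenyl]-3,3-dimethoxypropan-1-one (racemic) | COCOc1ccc(C(=O)C(C(OC)OC)c2cc(OC)c(OCOC)cc2OCc3ccccc3)c(O)c1 | intermediate
13 | 3-[2-(benzyloxy)-4-hydroxy-5-methoxyphenyl]-7-hydroxy-4H-chromen-4-one | COc1cc(-c2coc3cc(O)ccc3c2=O)c(OCc2ccccc2)cc1O | intermediate
14 | 3-[2-(benzyloxy)-5-methoxy-4-(methoxymethoxy)phenyl]-7-(methoxymethoxy)-4H-chromen-4-one | COc1cc(-c2coc3cc(OCOC)ccc3c2=O)c(OCc2ccccc2)cc1OCOC | intermediate
15 | 3-[2-hydroxy-5-methoxy-4-(methoxymethoxy)phenyl]-7-(methoxymethoxy)-4H-chromen-4-one | COc1cc(-c2coc3cc(OCOC)ccc3c2=O)c(O)cc1OCOC | intermediate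
16 | 3-[2-(allyloxy)-5-methoxy-4-(methoxymethoxy)phenyl]-7-(methoxymethoxy)-4H-chromen-4-one | COc1cc(-c2coc3cc(OCOC)ccc3c2=O)c(OCC=C)cc1OCOC | intermediate
17 | ortho-dienone, 3-[5-allyl-3-methoxy-4-(methoxymethoxy)-6-oxocyclohexa-1,3-dien-1-yl]-7-(methoxymethoxy)-4H-chromen-4-one (racemic, not isolated) | COC1=C(OCOC)C(CC=C)C(=O)C(-c2coc3cc(OCOC)ccc3c2=O)=C1 | intermediate
18 | 3-[3-allyl-2-hydroxy-5-methoxy-4-(methoxymethoxy)phenyl]-7-(methoxymethoxy)-4H-chromen-4-one | COc1cc(-c2coc3cc(OCOC)ccc3c2=O)c(O)c(CC=C)c1OCOC | intermediate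
19 | 3-[2-hydroxy-5-methoxy-4-(methoxymethoxy)-3-(3-methylbut-2-en-1-yl)phenyl]-7-(methoxymethoxy)-4H-chromen-4-one | COc1cc(-c2coc3cc(OCOC)ccc3c2=O)c(O)c(CC=C(C)C)c1OCOC | intermediate
20 | piscisoflavone A, 3-[2,4-dihydroxy-5-methoxy-3-(3-methylbut-2-en-1-yl)phenyl]-7-hydroxy-4H-chromen-4-one (achiral) | COc1cc(-c2coc3cc(O)ccc3c2=O)c(O)c(CC=C(C)C)c1O | target

**Totals**
Total step count: 14.
Longest linear sequence: 13 steps (steps 1 to 4, then 6 to 14, from isovanillin); step 5 is the one-step side branch for ring A.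

**Three steps most likely to fail, with fallbacks**

Step 7 (oxidative rearrangement). The nitric acid released can loosen the MOM ethers, and a freed phenol on the very electron-rich ring B would be over-oxidised by trivalent thallium. The fallback keeps the chalcone but makes the aryl-bearing carbon skeleton by the epoxide route; it sets out from 11 and comes back at 13. The chelated phenol of 11 is capped with NaH and MOMCl in DMF to give (E)-3-[2-(benzyloxy)-5-methoxy-4-(methoxymethoxy)phenyl]-1-[2,4-bis(methoxymethoxy)phenyl]prop-2-en-1-one F1. Weitz–Scheffer epoxidation (30% H2O2, NaOH, MeOH/acetone, 0 °C) then gives the racemic trans-epoxide [2,4-bis(methoxymethoxy)phenyl]{3-[2-(benzyloxy)-5-methoxy-4-(methoxymethoxy)phenyl]oxiran-2-yl}methanone F2. BF3·OEt2 in Et2O at 0 °C opens the epoxide at the benzylic carbon and triggers a 1,2-aroyl shift to the keto aldehyde 2-[2-(benzyloxy)-5-methoxy-4-(methoxymethoxy)phenyl]-3-[2,4-bis(methoxymethoxy)phenyl]-3-oxopropanal F3. Methanolic HCl at reflux strips the three MOM groups and closes ring C to give 13.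

Step 12 (Claisen rearrangement). At 190 °C the MOM ethers or the chromone may degrade, or the new allylphenol may cyclise to a dihydrobenzofuran. The fallback replaces the sigmatropic step by halogenation and cross-coupling; it sets out from 15 and comes back at 18. N-Iodosuccinimide in MeCN at 0 °C iodinates the only position ortho to the free phenol to give 3-[2-hydroxy-3-iodo-5-methoxy-4-(methoxymethoxy)phenyl]-7-(methoxymethoxy)-4H-chromen-4-one F4. Stille coupling with allyltributylstannane (Pd(PPh3)4, zerovalent palladium, LiCl, DMF, 90 °C) then gives 18.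

Step 14 (final MOM removal). Acid can add the flanking phenols across the prenyl double bond to give a 2,2-dimethylchroman. The fallback reverses the order so that acid never meets the prenyl group; it sets out from 18 and comes back at 20. Methanolic HCl at 40 °C removes both MOM groups from 18 (the terminal allyl alkene is far less prone to acid cyclisation) to give 3-(3-allyl-2,4-dihydroxy-5-methoxyphenyl)-7-hydroxy-4H-chromen-4-one F5. Cross-metathesis of this free triphenol with 2-methyl-2-butene and second-generation Grubbs catalyst (H2IMes)(PCy3)Cl2Ru=CHPh in DCM at 40 °C gives 20 directly.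

**Further compounds**
F1 | step 7 | (E)-3-[2-(benzyloxy)-5-methoxy-4-(methoxymethoxy)phenyl]-1-[2,4-bis(methoxymethoxy)phenyl]prop-2-en-1-one | COCOc1ccc(C(=O)/C=C/c2cc(OC)c(OCOC)cc2OCc3ccccc3)c(OCOC)c1
F2 | step 7 | [2,4-bis(methoxymethoxy)phenyl]{3-[2-(benzyloxy)-5-methoxy-4-(methoxymethoxy)phenyl]oxiran-2-yl}methanone (racemic trans-epoxide, one enantiomer drawn) | COCOc1ccc(C(=O)[C@H]2O[C@@H]2c3cc(OC)c(OCOC)cc3OCc4ccccc4)c(OCOC)c1
F3 | step 7 | 2-[2-(benzyloxy)-5-methoxy-4-(methoxymethoxy)phenyl]-3-[2,4-bis(methoxymethoxy)phenyl]-3-oxopropanal (racemic) | COCOc1ccc(C(=O)C(C=O)c2cc(OC)c(OCOC)cc2OCc3ccccc3)c(OCOC)c1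
F4 | step 12 | 3-[2-hydroxy-3-iodo-5-methoxy-4-(methoxymethoxy)phenyl]-7-(methoxymethoxy)-4H-chromen-4-one | COc1cc(-c2coc3cc(OCOC)ccc3c2=O)c(O)c(I)c1OCOC
F5 | step 14 | 3-(3-allyl-2,4-dihydroxy-5-methoxyphenyl)-7-hydroxy-4H-chromen-4-one | COc1cc(-c2coc3cc(O)ccc3c2=O)c(O)c(CC=C)c1O
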